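**Plan**

Rings: A = 4-hydroxy-3-methoxyphenyl, B = central arene, C = arene with the hydroxypropyl chain; dihydrofuran AB = O1, C2 (on ring A), C3 (CH2OH), C3a, C7a; dihydrofuran BC has primed numbers.
Retrosynthesis: with the three CH2OH groups taken back to methyl esters and the phenol to its benzyl ether, each dihydrofuran is cut at three bonds, in the order C2–C3 (then C2'–C3'), C3–C3a (C3'–C3a') and O1–C2 (O1'–C2'). This leaves 5-bromovanillin, a 4-benzyloxy-3-methoxybenzyl alcohol and an iodinated methyl dihydroferulate.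
Enabling feature: in each dihydrofuran C2 is an ether carbon bearing an aryl ring and C3 sits on the benzo ring ortho to O1, so a carbene at C3 finds the benzylic ether C2–H bond in a 1,5 relation and C2–C3 can be made by C–H insertion.
Forward: two Mitsunobu etherifications join A–CH2–O–B–CH2–O–C; an acetate unit is coupled at the ring C C–I bond, diazotised and inserted to close dihydrofuran BC first. After ester reduction and silylation the same three operations at the ring B C–Br bond close dihydrofuran AB, and reduction and deprotection finish.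
Stereochemistry: C2' and C2 (both R) come from the chiral catalyst Rh2(S-PTTL)4 in the two insertions; C3' and C3 come from methoxide equilibration of each kinetic cis ester to the trans ester (3'S and 3S after reduction).

Key step: step 12

Remark: Rh2(S-PTTL)4 (dirhodium tetrakis[N-phthaloyl-(S)-tert-leucinate]) is taken to give the (2R) sense of insertion at a benzylic ether CH2; should the sense prove opposite, Rh2(R-PTTL)4 replaces it in steps 7 and 12.

**Route**

Step 1
Reactants: 1 5-bromovanillin; 2 [4-(benzyloxy)-3-methoxyphenyl]methanol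
Product: 3 4-{[4-(benzyloxy)-3-methoxyphenyl]methoxy}-3-bromo-5-methoxybenzaldehyde
Conditions: PPh3, DIAD, THF, 0 °C to rt
Reagents that add atoms: none
Why: Mitsunobu etherification, in which the acidic aldehyde-bearing phenol of 1 is alkylated by the alkoxyphosphonium ion of the primary benzylic alcohol 2 under neutral conditions that leave the aldehyde and the C–Br bond alone.

Step 2
Reactants: 3 ring AB aldehyde
Product: 4 (4-{[4-(benzyloxy)-3-methoxyphenyl]methoxy}-3-bromo-5-methoxyphenyl)methanol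
Conditions: NaBH4, MeOH/THF, 0 °C
Reagents that add atoms: none
Why: Borohydride reduction of an aromatic aldehyde to the benzylic alcohol, to which the aryl bromide and the benzylic ethers are inert.

Step 3
Reactants: 5 methyl 3-(4-hydroxy-3-methoxyphenyl)propanoate
Product: 6 methyl 3-(4-hydroxy-3-iodo-5-methoxyphenyl)propanoate
Conditions: NaI, NaOH (1 equiv each), MeOH, 0 °C, aq NaOCl (1 equiv) added dropwise
Reagents that add atoms: sodium iodide, [Na+].[I-]
Why: Electrophilic aromatic iodination of a phenoxide by hypoiodite made from NaI and NaOCl, directed to the only free position ortho to the phenoxide oxygen because the para position carries the side chain.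

Step 4
Reactants: 4 ring AB benzylic alcohol; 6 ring C iodophenol
Product: 7 methyl 3-{4-[(4-{[4-(benzyloxy)-3-methoxyphenyl]methoxy}-3-bromo-5-methoxyphenyl)methoxy]-3-iodo-5-methoxyphenyl}propanoate
Conditions: PPh3, DIAD, THF, 0 °C to rt
Reagents that add atoms: none
Why: Mitsunobu etherification, favoured because the ortho iodine makes phenol 6 acidic enough for the betaine and because the neutral conditions avoid ionising the p-alkoxybenzylic alcohol 4.

Step 5
Reactants: 7 iodo bromo triaryl diether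
Product: 8 methyl 3-{4-[(4-{[4-(benzyloxy)-3-methoxyphenyl]methoxy}-3-bromo-5-methoxyphenyl)methoxy]-3-methoxy-5-(2-methoxy-2-oxoethyl)phenyl}propanoate
Conditions: BrZnCH2CO2Me (preformed from methyl bromoacetate and Zn dust in THF), Pd(PPh3)4 (5 mol %), THF, 40 °C
Reagents that add atoms: bromo(2-methoxy-2-oxoethyl)zinc, COC(=O)C[Zn]Br
Why: Negishi-type α-arylation of a Reformatsky zinc enolate, in which the zerovalent palladium complex Pd(PPh3)4 adds to the C–I bond far faster than to the electron-rich C–Br bond, so only ring C receives the acetate unit.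

Step 6
Reactants: 8 ring C arylacetate
Product: 9 methyl 3-{4-[(4-{[4-(benzyloxy)-3-methoxyphenyl]methoxy}-3-bromo-5-methoxyphenyl)methoxy]-3-(1-diazo-2-methoxy-2-oxoethyl)-5-methoxyphenyl}propanoate
Conditions: p-ABSA, DBU, MeCN, 0 °C to rt
Reagents that add atoms: 4-acetamidobenzenesulfonyl azide (p-ABSA), CC(=O)Nc1ccc(cc1)S(=O)(=O)N=[N+]=[N-]
Why: Regitz diazo transfer, in which DBU deprotonates only the benzylic arylacetate CH2 (the propanoate CH2 is far less acidic) and the enolate takes N2 from the sulfonyl azide.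

Step 7
Reactants: 9 ring C aryldiazoacetate
Product: 11 methyl (2R,3R)-2-(4-{[4-(benzyloxy)-3-methoxyphenyl]methoxy}-3-bromo-5-methoxyphenyl)-7-methoxy-5-(3-methoxy-3-oxopropyl)-2,3-dihydro-1-benzofuran-3-carboxylate (2,3-trans), via cis-(2R,3S) BC ester 10 (not isolated)
Conditions: Rh2(S-PTTL)4 (1 mol %), toluene, −60 °C; then NaOMe, MeOH, 0 °C to rt
Reagents that add atoms: none
Why: Dirhodium carboxylate-catalysed intramolecular 1,5 C–H insertion of the aryldiazoacetate-derived carbene into the ring B benzylic ether CH2 closes dihydrofuran BC with C2' set as R by the chiral phthaloyl-tert-leucinate ligands, and methoxide then equilibrates C3' through the ester enolate to the more stable trans (3'R) ester.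

Step 8
Reactants: 11 trans BC diester
Product: 12 3-[(2R,3S)-2-(4-{[4-(benzyloxy)-3-methoxyphenyl]methoxy}-3-bromo-5-methoxyphenyl)-3-(hydroxymethyl)-7-methoxy-2,3-dihydro-1-benzofuran-5-yl]propan-1-ol
Conditions: i-Bu2AlH (excess), CH2Cl2, −78 to 0 °C; aq KNaC4H4O6 (potassium sodium tartrate) work-up
Reagents that add atoms: none
Why: Hydride reduction of both methyl esters to primary alcohols with a non-basic aluminium hydride that neither epimerises C3' nor touches the aryl bromide.

Step 9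
Reactants: 12 BC diol
Product: 13 (2R,3S)-2-(4-{[4-(benzyloxy)-3-methoxyphenyl]methoxy}-3-bromo-5-methoxyphenyl)-3-{[(tert-butyldimethylsilyl)oxy]methyl}-5-{3-[(tert-butyldimethylsilyl)oxy]propyl}-7-methoxy-2,3-dihydro-1-benzofuran
Conditions: TBSCl, imidazole, DMF, rt
Reagents that add atoms: tert-butyldimethylsilyl chloride (TBSCl), CC(C)(C)[Si](C)(C)Cl
Why: Standard silylation of two primary alcohols, giving ethers that are inert to zinc enolates, DBU, rhodium carbenes, methoxide and LiAlH4.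

Step 10
Reactants: 13 bis-silyl ether aryl bromide
Product: 14 methyl 2-(2-{[4-(benzyloxy)-3-methoxyphenyl]methoxy}-5-[(2R,3S)-3-{[(tert-butyldimethylsilyl)oxy]methyl}-5-{3-[(tert-butyldimethylsilyl)oxy]propyl}-7-methoxy-2,3-dihydro-1-benzofuran-2-yl]-3-methoxyphenyl)acetate
Conditions: BrZnCH2CO2Me, Pd2(dba)3 (2.5 mol %), XPhos (10 mol %), THF, 60 °C
Reagents that add atoms: bromo(2-methoxy-2-oxoethyl)zinc, COC(=O)C[Zn]Br
Why: Negishi-type α-arylation of the Reformatsky zinc enolate at the aryl bromide, using a zerovalent palladium catalyst with the bulky biaryl phosphine XPhos because the C–Br bond is electron-rich and ortho-substituted.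

Step 11
Reactants: 14 ring B arylacetate
Product: 15 methyl 2-(2-{[4-(benzyloxy)-3-methoxyphenyl]methoxy}-5-[(2R,3S)-3-{[(tert-butyldimethylsilyl)oxy]methyl}-5-{3-[(tert-butyldimethylsilyl)oxy]propyl}-7-methoxy-2,3-dihydro-1-benzofuran-2-yl]-3-methoxyphenyl)-2-diazoacetate
Conditions: p-ABSA, DBU, MeCN, 0 °C to rt
Reagents that add atoms: 4-acetamidobenzenesulfonyl azide (p-ABSA), CC(=O)Nc1ccc(cc1)S(=O)(=O)N=[N+]=[N-]
Why: Regitz diazo transfer to the only acidic CH2 group of the molecule, the ring B arylacetate.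

Step 12
Reactants: 15 ring B aryldiazoacetate
Product: 17 methyl (2R,3R)-2-[4-(benzyloxy)-3-methoxyphenyl]-5-[(2R,3S)-3-{[(tert-butyldimethylsilyl)oxy]methyl}-5-{3-[(tert-butyldimethylsilyl)oxy]propyl}-7-methoxy-2,3-dihydro-1-benzofuran-2-yl]-7-methoxy-2,3-dihydro-1-benzofuran-3-carboxylate (2,3-trans), via cis-(2R,3S) AB ester 16 (not isolated)
Conditions: Rh2(S-PTTL)4 (2 mol %), toluene, −60 °C; then NaOMe, MeOH, 0 °C to rt
Reagents that add atoms: none
Why: The divalent rhodium carboxylate dimer expels N2 from the diazoacetate and the resulting donor/acceptor carbene carbon (the future C3) engages one hydrogen of the ring A O–CH2 group through a three-centre transition state in which hydride shift runs ahead of C–C bond formation, so that the C2–C3 bond is made. The closest known reaction type is the enantioselective dirhodium carboxylate-catalysed intramolecular C–H insertion of ortho-benzyloxy aryldiazoacetates, the same reaction as in step 7. Dihydrofuran AB closes as a five-membered ring by 1,5 insertion, with O1, C7a and C3a already in place and the carbene carbon bonding to the benzylic ether carbon. C2 is set as R by the chiral ligand sphere of the catalyst, which tells apart the two diastereotopic hydrogens of the CH2 group, and C3 is set afterwards when methoxide converts the kinetic cis ester through its enolate into the trans (3R) ester, C2 carrying no acidic hydrogen. The step needs site selectivity and catalyst control over the existing C2' and C3' centres: the ring A CH2 is the only C–H bond that can reach the carbene through a five-membered transition state and is activated by the ether oxygen and the electron-rich aryl group, the other activated C–H bonds (C2'–H, OCH3, OCH2Ph, silyl ether CH2) are out of reach, and the old stereocentres lie meta across ring B, too far away to override the ligands.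

Step 13
Reactants: 17 trans AB methyl ester
Product: 18 {(2R,3S)-2-[4-(benzyloxy)-3-methoxyphenyl]-5-[(2R,3S)-3-{[(tert-butyldimethylsilyl)oxy]methyl}-5-{3-[(tert-butyldimethylsilyl)oxy]propyl}-7-methoxy-2,3-dihydro-1-benzofuran-2-yl]-7-methoxy-2,3-dihydro-1-benzofuran-3-yl}methanol
Conditions: LiAlH4, THF, 0 °C
Reagents that add atoms: none
Why: LiAlH4 reduction of the methyl ester to the primary alcohol, fast enough at 0 °C that C3 is not enolised and leaving silyl and benzyl ethers intact.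

Step 14
Reactants: 18 bis-silyl ether alcohol
Product: 19 3-[(2R,3S)-2-{(2R,3S)-2-[4-(benzyloxy)-3-methoxyphenyl]-3-(hydroxymethyl)-7-methoxy-2,3-dihydro-1-benzofuran-5-yl}-3-(hydroxymethyl)-7-methoxy-2,3-dihydro-1-benzofuran-5-yl]propan-1-ol
Conditions: TBAF, THF, 0 °C to rt
Reagents that add atoms: none
Why: Fluoride-induced cleavage of both silyl ethers, done while the ring A phenol is still benzylated so that no phenoxide para to the C2 ether carbon is exposed to the basic fluoride.

Step 15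
Reactants: 19 triol benzyl ether
Product: 20 4-[(2R,3S)-3-(hydroxymethyl)-5-[(2R,3S)-3-(hydroxymethyl)-5-(3-hydroxypropyl)-7-methoxy-2,3-dihydro-1-benzofuran-2-yl]-7-methoxy-2,3-dihydro-1-benzofuran-2-yl]-2-methoxyphenol (CNP0599161.1)
Conditions: H2 (1 atm), 10% Pd/C, EtOAc, rt
Reagents that add atoms: none
Why: Hydrogenolysis of the aryl benzyl ether over palladium on carbon, which should be much faster than cleavage of the cyclic benzylic C2–O and C2'–O bonds if the reaction is stopped at full conversion.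

**Compound list**

1 | 5-bromovanillin (3-bromo-4-hydroxy-5-methoxybenzaldehyde) | COc1cc(C=O)cc(Br)c1O | starting material
2 | [4-(benzyloxy)-3-methoxyphenyl]methanol | COc1cc(CO)ccc1OCc1ccccc1 | starting material
3 | 4-{[4-(benzyloxy)-3-methoxyphenyl]methoxy}-3-bromo-5-methoxybenzaldehyde | COc1cc(COc2c(OC)cc(C=O)cc2Br)ccc1OCc1ccccc1 | intermediate
4 | (4-{[4-(benzyloxy)-3-methoxyphenyl]methoxy}-3-bromo-5-methoxyphenyl)methanol | COc1cc(COc2c(OC)cc(CO)cc2Br)ccc1OCc1ccccc1 | intermediate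
5 | methyl 3-(4-hydroxy-3-methoxyphenyl)propanoate (methyl dihydroferulate) | COC(=O)CCc1ccc(O)c(OC)c1 | starting material
6 | methyl 3-(4-hydroxy-3-iodo-5-methoxyphenyl)propanoate | COC(=O)CCc1cc(I)c(O)c(OC)c1 | intermediate
7 | methyl 3-{4-[(4-{[4-(benzyloxy)-3-methoxyphenyl]methoxy}-3-bromo-5-methoxyphenyl)methoxy]-3-iodo-5-methoxyphenyl}propanoate | COc1cc(COc2c(OC)cc(COc3c(OC)cc(CCC(=O)OC)cc3I)cc2Br)ccc1OCc1ccccc1 | intermediate
8 | methyl 3-{4-[(4-{[4-(benzyloxy)-3-methoxyphenyl]methoxy}-3-bromo-5-methoxyphenyl)methoxy]-3-methoxy-5-(2-methoxy-2-oxoethyl)phenyl}propanoate | COc1cc(COc2c(OC)cc(COc3c(OC)cc(CCC(=O)OC)cc3CC(=O)OC)cc2Br)ccc1OCc1ccccc1 | intermediate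
9 | methyl 3-{4-[(4-{[4-(benzyloxy)-3-methoxyphenyl]methoxy}-3-bromo-5-methoxyphenyl)methoxy]-3-(1-diazo-2-methoxy-2-oxoethyl)-5-methoxyphenyl}propanoate | COc1cc(COc2c(OC)cc(COc3c(OC)cc(CCC(=O)OC)cc3C(=[N+]=[N-])C(=O)OC)cc2Br)ccc1OCc1ccccc1 | intermediate
10 | methyl (2R,3S)-2-(4-{[4-(benzyloxy)-3-methoxyphenyl]methoxy}-3-bromo-5-methoxyphenyl)-7-methoxy-5-(3-methoxy-3-oxopropyl)-2,3-dihydro-1-benzofuran-3-carboxylate (2,3-cis) | COc1cc(COc2c(OC)cc([C@@H]3Oc4c(OC)cc(CCC(=O)OC)cc4[C@@H]3C(=O)OC)cc2Br)ccc1OCc1ccccc1 | intermediate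
11 | methyl (2R,3R)-2-(4-{[4-(benzyloxy)-3-methoxyphenyl]methoxy}-3-bromo-5-methoxyphenyl)-7-methoxy-5-(3-methoxy-3-oxopropyl)-2,3-dihydro-1-benzofuran-3-carboxylate (2,3-trans) | COc1cc(COc2c(OC)cc([C@@H]3Oc4c(OC)cc(CCC(=O)OC)cc4[C@H]3C(=O)OC)cc2Br)ccc1OCc1ccccc1 | intermediate
12 | 3-[(2R,3S)-2-(4-{[4-(benzyloxy)-3-methoxyphenyl]methoxy}-3-bromo-5-methoxyphenyl)-3-(hydroxymethyl)-7-methoxy-2,3-dihydro-1-benzofuran-5-yl]propan-1-ol | COc1cc(COc2c(OC)cc([C@@H]3Oc4c(OC)cc(CCCO)cc4[C@H]3CO)cc2Br)ccc1OCc1ccccc1 | intermediate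
13 | (2R,3S)-2-(4-{[4-(benzyloxy)-3-methoxyphenyl]methoxy}-3-bromo-5-methoxyphenyl)-3-{[(tert-butyldimethylsilyl)oxy]methyl}-5-{3-[(tert-butyldimethylsilyl)oxy]propyl}-7-methoxy-2,3-dihydro-1-benzofuran | COc1cc(COc2c(OC)cc([C@@H]3Oc4c(OC)cc(CCCO[Si](C)(C)C(C)(C)C)cc4[C@H]3CO[Si](C)(C)C(C)(C)C)cc2Br)ccc1OCc1ccccc1 | intermediate
14 | methyl 2-(2-{[4-(benzyloxy)-3-methoxyphenyl]methoxy}-5-[(2R,3S)-3-{[(tert-butyldimethylsilyl)oxy]methyl}-5-{3-[(tert-butyldimethylsilyl)oxy]propyl}-7-methoxy-2,3-dihydro-1-benzofuran-2-yl]-3-methoxyphenyl)acetate | COc1cc(COc2c(OC)cc([C@@H]3Oc4c(OC)cc(CCCO[Si](C)(C)C(C)(C)C)cc4[C@H]3CO[Si](C)(C)C(C)(C)C)cc2CC(=O)OC)ccc1OCc1ccccc1 | intermediate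
15 | methyl 2-(2-{[4-(benzyloxy)-3-methoxyphenyl]methoxy}-5-[(2R,3S)-3-{[(tert-butyldimethylsilyl)oxy]methyl}-5-{3-[(tert-butyldimethylsilyl)oxy]propyl}-7-methoxy-2,3-dihydro-1-benzofuran-2-yl]-3-methoxyphenyl)-2-diazoacetate | COc1cc(COc2c(OC)cc([C@@H]3Oc4c(OC)cc(CCCO[Si](C)(C)C(C)(C)C)cc4[C@H]3CO[Si](C)(C)C(C)(C)C)cc2C(=[N+]=[N-])C(=O)OC)ccc1OCc1ccccc1 | intermediate
16 | methyl (2R,3S)-2-[4-(benzyloxy)-3-methoxyphenyl]-5-[(2R,3S)-3-{[(tert-butyldimethylsilyl)oxy]methyl}-5-{3-[(tert-butyldimethylsilyl)oxy]propyl}-7-methoxy-2,3-dihydro-1-benzofuran-2-yl]-7-methoxy-2,3-dihydro-1-benzofuran-3-carboxylate (2,3-cis) | COc1cc([C@@H]2Oc3c(OC)cc([C@@H]4Oc5c(OC)cc(CCCO[Si](C)(C)C(C)(C)C)cc5[C@H]4CO[Si](C)(C)C(C)(C)C)cc3[C@@H]2C(=O)OC)ccc1OCc1ccccc1 | intermediate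
17 | methyl (2R,3R)-2-[4-(benzyloxy)-3-methoxyphenyl]-5-[(2R,3S)-3-{[(tert-butyldimethylsilyl)oxy]methyl}-5-{3-[(tert-butyldimethylsilyl)oxy]propyl}-7-methoxy-2,3-dihydro-1-benzofuran-2-yl]-7-methoxy-2,3-dihydro-1-benzofuran-3-carboxylate (2,3-trans) | COc1cc([C@@H]2Oc3c(OC)cc([C@@H]4Oc5c(OC)cc(CCCO[Si](C)(C)C(C)(C)C)cc5[C@H]4CO[Si](C)(C)C(C)(C)C)cc3[C@H]2C(=O)OC)ccc1OCc1ccccc1 | intermediate
18 | {(2R,3S)-2-[4-(benzyloxy)-3-methoxyphenyl]-5-[(2R,3S)-3-{[(tert-butyldimethylsilyl)oxy]methyl}-5-{3-[(tert-butyldimethylsilyl)oxy]propyl}-7-methoxy-2,3-dihydro-1-benzofuran-2-yl]-7-methoxy-2,3-dihydro-1-benzofuran-3-yl}methanol | COc1cc([C@@H]2Oc3c(OC)cc([C@@H]4Oc5c(OC)cc(CCCO[Si](C)(C)C(C)(C)C)cc5[C@H]4CO[Si](C)(C)C(C)(C)C)cc3[C@H]2CO)ccc1OCc1ccccc1 | intermediate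
19 | 3-[(2R,3S)-2-{(2R,3S)-2-[4-(benzyloxy)-3-methoxyphenyl]-3-(hydroxymethyl)-7-methoxy-2,3-dihydro-1-benzofuran-5-yl}-3-(hydroxymethyl)-7-methoxy-2,3-dihydro-1-benzofuran-5-yl]propan-1-ol | COc1cc([C@@H]2Oc3c(OC)cc([C@@H]4Oc5c(OC)cc(CCCO)cc5[C@H]4CO)cc3[C@H]2CO)ccc1OCc1ccccc1 | intermediate
20 | 4-[(2R,3S)-3-(hydroxymethyl)-5-[(2R,3S)-3-(hydroxymethyl)-5-(3-hydroxypropyl)-7-methoxy-2,3-dihydro-1-benzofuran-2-yl]-7-methoxy-2,3-dihydro-1-benzofuran-2-yl]-2-methoxyphenol | COc1cc([C@@H]2Oc3c(OC)cc([C@@H]4Oc5c(OC)cc(CCCO)cc5[C@H]4CO)cc3[C@H]2CO)ccc1O | target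

**Step count and risks**

Total steps: 15. Longest linear sequence: 14 steps (from 1 or 2 through steps 1, 2 and 4 to 15); the ring C branch (step 3) joins at step 4.

Steps most likely to fail:

Step 12. The facial selection between the two hydrogens of the ring A O–CH2 group may be poor, because the chiral catalyst now meets a large substrate that already carries two stereocentres. The fallback adds a second control element on the carbene ester (double stereodifferentiation with a lactamide auxiliary). It sets out from 14: saponification (LiOH, THF/MeOH/H2O) should give the ring B arylacetic acid F1, and Steglich esterification (EDC, DMAP, CH2Cl2) with (R)-2-hydroxy-1-(pyrrolidin-1-yl)propan-1-one the lactamide ester F2. Regitz diazo transfer (p-ABSA, DBU) gives the diazo lactamide ester F3, and insertion with Rh2(DOSP)4 (dirhodium tetrakis[N-(4-dodecylbenzenesulfonyl)prolinate]; its enantiomer is chosen so that lactamide and catalyst are the matched pair for the 2R series) should give the dihydrobenzofuran lactamide ester F4. NaOMe in MeOH then exchanges the auxiliary for methoxide and equilibrates C3, which comes back to the route at 17.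

Step 5. Oxidative addition may not discriminate fully between C–I and C–Br, or the methyl zinc enolate may self-condense before transmetalation. The fallback sets out from 7 and uses a copper-catalysed Ullmann-type C-arylation of dimethyl malonate (CuI, 2-picolinic acid, Cs2CO3, dioxane, rt to 40 °C), a process that leaves aryl bromides untouched at this temperature, to give the ring C arylmalonate F5. Krapcho dealkoxycarbonylation (LiCl, wet DMSO, 130 °C) removes one ester group and comes back to the route at 8.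

Step 10. Oxidative addition and transmetalation at the hindered, electron-rich C–Br bond may be sluggish, with protodehalogenation taking over. The fallback sets out from 13: bromine–lithium exchange (n-BuLi, THF, −78 °C) and inverse addition to dimethyl oxalate should give the ring B α-keto ester F6, and condensation with tosylhydrazide the tosylhydrazone F7. Base (DBU, CH2Cl2; Bamford–Stevens diazo formation) then gives the diazo ester, which comes back to the route at 15 without passing through 14.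

**Further compounds**

F1 | step 12 | 2-(2-{[4-(benzyloxy)-3-methoxyphenyl]methoxy}-5-[(2R,3S)-3-{[(tert-butyldimethylsilyl)oxy]methyl}-5-{3-[(tert-butyldimethylsilyl)oxy]propyl}-7-methoxy-2,3-dihydro-1-benzofuran-2-yl]-3-methoxyphenyl)acetic acid | COc1cc(COc2c(OC)cc([C@@H]3Oc4c(OC)cc(CCCO[Si](C)(C)C(C)(C)C)cc4[C@H]3CO[Si](C)(C)C(C)(C)C)cc2CC(=O)O)ccc1OCc1ccccc1
F2 | step 12 | (R)-1-oxo-1-(pyrrolidin-1-yl)propan-2-yl ester of acid F1 | COc1cc(COc2c(OC)cc([C@@H]3Oc4c(OC)cc(CCCO[Si](C)(C)C(C)(C)C)cc4[C@H]3CO[Si](C)(C)C(C)(C)C)cc2CC(=O)O[C@H](C)C(=O)N5CCCC5)ccc1OCc1ccccc1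
F3 | step 12 | 2-diazo derivative of lactamide ester F2 | COc1cc(COc2c(OC)cc([C@@H]3Oc4c(OC)cc(CCCO[Si](C)(C)C(C)(C)C)cc4[C@H]3CO[Si](C)(C)C(C)(C)C)cc2C(=[N+]=[N-])C(=O)O[C@H](C)C(=O)N5CCCC5)ccc1OCc1ccccc1
F4 | step 12 | (R)-1-oxo-1-(pyrrolidin-1-yl)propan-2-yl (2R,3R)-2-[4-(benzyloxy)-3-methoxyphenyl]-5-[(2R,3S)-3-{[(tert-butyldimethylsilyl)oxy]methyl}-5-{3-[(tert-butyldimethylsilyl)oxy]propyl}-7-methoxy-2,3-dihydro-1-benzofuran-2-yl]-7-methoxy-2,3-dihydro-1-benzofuran-3-carboxylate | COc1cc([C@@H]2Oc3c(OC)cc([C@@H]4Oc5c(OC)cc(CCCO[Si](C)(C)C(C)(C)C)cc5[C@H]4CO[Si](C)(C)C(C)(C)C)cc3[C@H]2C(=O)O[C@H](C)C(=O)N6CCCC6)ccc1OCc1ccccc1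
F5 | step 5 | dimethyl 2-{2-[(4-{[4-(benzyloxy)-3-methoxyphenyl]methoxy}-3-bromo-5-methoxyphenyl)methoxy]-3-methoxy-5-(3-methoxy-3-oxopropyl)phenyl}propanedioate | COc1cc(COc2c(OC)cc(COc3c(OC)cc(CCC(=O)OC)cc3C(C(=O)OC)C(=O)OC)cc2Br)ccc1OCc1ccccc1
F6 | step 10 | methyl 2-(2-{[4-(benzyloxy)-3-methoxyphenyl]methoxy}-5-[(2R,3S)-3-{[(tert-butyldimethylsilyl)oxy]methyl}-5-{3-[(tert-butyldimethylsilyl)oxy]propyl}-7-methoxy-2,3-dihydro-1-benzofuran-2-yl]-3-methoxyphenyl)-2-oxoacetate | COc1cc(COc2c(OC)cc([C@@H]3Oc4c(OC)cc(CCCO[Si](C)(C)C(C)(C)C)cc4[C@H]3CO[Si](C)(C)C(C)(C)C)cc2C(=O)C(=O)OC)ccc1OCc1ccccc1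
F7 | step 10 | tosylhydrazone of keto ester F6 | COc1cc(COc2c(OC)cc([C@@H]3Oc4c(OC)cc(CCCO[Si](C)(C)C(C)(C)C)cc4[C@H]3CO[Si](C)(C)C(C)(C)C)cc2C(=NNS(=O)(=O)c5ccc(C)cc5)C(=O)OC)ccc1OCc1ccccc1
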